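**Conventions.** Ring A is the 3,5-dimethoxy-4-oxyphenyl ring on C2. Ring B is the dihydrofuran (O1, C2, C3, C3a, C7a). Ring C is the benzo ring carrying the formyl group at C5 and a methoxy group at C7. Ring D is the guaiacyl ring of the glycerol unit, whose chain is Cα (benzylic carbinol), Cβ (aryloxy carbon) and Cγ (CH2OH). C7, C8 and C9 are the side-chain carbons of the cinnamoyl unit that become C2, C3 and the C3 substituent.

## The problem

Target 20 joins a trans-2-aryl-3-hydroxymethyl-2,3-dihydrobenzofuran (rings B and C) through the phenol oxygen of ring A to Cβ of a guaiacylglycerol. It has four stereocentres in two pairs: C2/C3 (2R,3S, trans) and Cα/Cβ (S,R; erythro, that is anti in the zigzag drawing). The pairs are insulated from each other by ring A, so each needs its own source of absolute configuration. Within the first pair C3 can direct C2, because closing ring B places the aryl group trans to the C3 substituent. Within the second pair Cβ directs Cα only weakly, so both are best set together by a reagent. Several groups rule out rough treatment: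

- The ring C aldehyde is attacked by hydrides, enolates and peroxides.
- The Cα carbinol sits para to the ring D oxygen. Acid ionises it, and a leaving group on Cα with a free ring D phenoxide gives a quinone methide.
- The C2–O1 bond is a benzylic aryl ether para to the ring A oxygen, so hydrogenolysis and strong acid are excluded.
- C3 is prone to ring opening under base for as long as it carries an acyl group.

The feature that opens the molecule is that C3–C3a and O1–C2 are the 8–5 and 7–O links of a phenylcoumaran. Ring A with C2, C3 and the C3 carbon is a sinapoyl unit, and ring C with its para formyl group is vanillin. Ring A has both positions ortho to oxygen methoxylated and can therefore couple only through C8. Vanillin has no side-chain radical site and can offer only C5 or O4. Only one phenylcoumaran can result from the pair.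

## Retrosynthesis

**Unmasking (20 from 19, 19 from 17 through 18).** No skeletal bond is cut. The ring D phenol of 20 is traced to the triisopropylsilyl ether 19, removed last by buffered fluoride. Compound 19 is traced to 17, in which the C3 carboxyl and the Cγ carboxyl are both N-acyloxazolidinones, Cα carries an ester and the aldehyde is a dioxolane. One hydride operation gives 18, and its mildly acidic quench frees the aldehyde. A benzyl ether on ring D was rejected because of the two benzylic C–O bonds and the aldehyde. An acyl group on the ring D phenol was rejected because hydride would free the phenoxide while the Cα ester is still present. The forward steps must leave Cα untouched.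

**Inversion at Cα (17 from 16).** The Cα–O bond is cut and remade with inversion. The dependable auxiliary aldol of an aryloxyacetyl imide gives the syn adduct, which corresponds to the threo glycerol, whereas 20 is erythro. Direct anti-aldol methods are poorly documented for aryloxyacetyl donors. Inverting Cβ instead would require SN2 attack of a hindered 2,6-dimethoxyphenoxide at a branched secondary carbon. Inversion of the single free hydroxyl of 16 by a carboxylate under Mitsunobu conditions is the documented way from threo to erythro in this class. The forward reaction must substitute faster than it eliminates.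

**Cα–Cβ bond (16 from 13 and 14 through 15).** The cut turns ring D and Cα into the silylated vanillin 14 and leaves the aryloxyacetyl imide 13. The boron enolate 15 sets Cα and Cβ under control of the auxiliary alone, which is what the remote C2/C3 pair requires. The forward reaction must enolise only the unbranched acyl group of 13 and must spare the dioxolane.

**Cβ–O ether and aldehyde mask (13 from 12 and 4a; 12 from 11).** The ether is cut at O–Cβ while Cβ is still a CH2 group. It is then a Williamson alkylation of the ring A phenol of 12 by the bromoacetyl imide 4a, the easiest possible substitution for a hindered phenoxide. Compound 12 is the dioxolane of 11. The C3 auxiliary is deliberately kept as the protecting group of the C3 carboxyl until the final hydride step, which saves a reduction and a silylation.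

**Key disconnection (11 from 8 and 9 through 10).** C3–C3a and O1–C2 are cut together. This opens ring B and divides the phenylcoumaran into the sinapoyl imide 8 and vanillin 9. A one-electron oxidant joins C8 of 8 to C5 of 9, and the phenol–quinone methide 10 closes ring B. The cut removes one ring, two skeletal bonds and both ring stereocentres. It delivers the ring A phenol, the ring C aldehyde and the C3 carboxyl in the oxidation states needed next. The forward reaction must favour cross-coupling over homo-coupling, C5 over O4 of vanillin, and one face of C8.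

**Simple pieces (8 from 6 and 7; 6 from 4 through 5; 4 from 1 and 2 through 3; 14 from 9).** The C7=C8 double bond of 8 is cut as a Wittig olefination of syringaldehyde 7 with the stabilised ylide 6, so that no phenol protection is needed. The ylide comes from the bromoacetyl imide 4, whose (S) form 4a later supplies Cβ and Cγ. Imide 4 is the N-acylation product of oxazolidinone 1 and bromoacetyl bromide 2. Aldehyde 14 is silylated vanillin 9.

## Roads not taken

**Alternative 1:** The cut lies in the glycerol chain. Cβ–O and Cα–Cβ are formed together from three pieces: the ring A phenol of a finished, protected phenylcoumaran A2, ethyl diazoacetate A3 and O-benzylvanillin A4. In the forward step Rh2(OAc)4 turns A3 into a carbenoid and the phenol oxygen of A2 attacks it. The oxonium ylide is then trapped by A4, activated by a chiral BINOL–Zr(OtBu)4 complex, to give the erythro hydroxy ester A1.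

- Merits: two bonds and both side-chain stereocentres arise in one catalytic step, directly erythro, with no auxiliary and no inversion. For the side chain alone this is shorter than steps 6, 8 and 9 here.
- Weak points: the route does not address rings B and C, so A2 would itself need a phenylcoumaran synthesis such as the coupling used here. An ylide from a phenol and an acceptor-only carbenoid collapses easily by proton shift to the plain O–H insertion product. The trap is an electron-rich, weakly electrophilic aldehyde, and the phenol is flanked by two methoxy groups. Relative and absolute configuration rest on the catalyst alone. The benzyl ether on ring D would later meet the hydrogenolysis problem.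
- Comparison: the chosen plan spends three more steps and a second equivalent of auxiliary on the side chain. It offers in return reaction classes of predictable stereochemical outcome and imide intermediates at which diastereomeric purity can be checked and raised.

**Alternative 2:** The cut is C3–C3a, made by rearrangement instead of coupling. The ester A5 is traced to the six-membered (2R)-flavanone A6. In the forward step PhI(OAc)2 (trivalent iodine) with H2SO4 in trimethyl orthoformate attacks C3 of the enol ether of A6. The benzo ring carbon migrates from the carbonyl carbon to C3 as iodobenzene leaves, the ring contracts, and the former carbonyl carbon ends as the methyl ester.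

- Merits: the chemistry is ionic and scalable, gives no statistical mixture and gives the trans product. In certainty of the bond-forming event it is better than the radical cross-coupling.
- Weak points: the C2 configuration must come from an enantioselective flavanone synthesis. It must then survive a strongly acidic medium in which flavanones open reversibly to hydroxychalcones. The oxidant forces a mesylate onto the ring A phenol and a bromine as placeholder for the aldehyde. After the contraction, bromine-to-formyl exchange, demesylation beside a base-sensitive C3 ester and ester reduction are still needed before the side chain can be started.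
- Comparison: the chosen plan reaches the free ring A phenol, the ring C aldehyde and the C3 carboxyl in one step from 8 and 9. Against the greater reliability of alternative 2 it sets this brevity, the low cost of both coupling partners and the separability of the diastereomeric products.

**Alternative 3:** The cut removes O1–C2 and the C3–carboxyl bond from a planar benzofuran. A7 is made from the alkynylphenol A8. In the forward step PdCl2 (divalent palladium) activates the alkyne for attack by the phenol oxygen. The 3-benzofuranylpalladium inserts CO and is cleaved by methanol, and CuCl2 reoxidises the zerovalent palladium.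

- Merits: it is convergent and regiochemically unambiguous, and the aldehyde is already in place. Of the four routes it has the best chance of a high-yielding ring-forming step.
- Weak points: A7 has no stereocentre. C2 and C3 must be created afterwards by reducing a tetrasubstituted, electron-rich double bond. Magnesium in methanol would give the trans ester, but racemic and not in the presence of a free aldehyde. Enantioselective hydrogenation of such benzofurans is not general, so a resolution would be needed. The ring A benzyl ether again calls for hydrogenolysis.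
- Comparison: for racemic material alternative 3 would be preferred. For the single enantiomer the chosen plan sets both ring stereocentres in the bond-forming step and uses the auxiliary to reach diastereomeric purity.

Key step: step 4

**Assumption:** on the cinnamoyl unit, the route is written for the enantiomer of the 4-benzyl auxiliary that favours the (2R,3R) ring in step 4. Because the two trans products are diastereomers and are separated, the (2R,3R) isomer 11 alone is carried forward.

## Route

Step 1
Reactants: 1 4-benzyloxazolidin-2-one; 2 bromoacetyl bromide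
Product: 4 4-benzyl-3-(2-bromoacetyl)oxazolidin-2-one, via lithium oxazolidinide 3 (not isolated)
Conditions: n-BuLi, THF, −78 °C; then 2, −78 to 0 °C
Reagents that add atoms: n-butyllithium, [Li]CCCC (its lithium is held only in intermediate 3)
Why: N-acylation of the lithiated oxazolidinone by the acyl bromide outruns attack at the C–Br bond at low temperature; this is the standard preparation of haloacetyl imides and leaves the stereocentre of 1 untouched.

Step 2
Reactants: 4 4-benzyl-3-(2-bromoacetyl)oxazolidin-2-one
Product: 6 4-benzyl-3-[2-(triphenylphosphoranylidene)acetyl]oxazolidin-2-one, via phosphonium bromide 5 (not isolated)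
Conditions: PPh3, toluene, rt; then Et3N, CH2Cl2, 0 °C
Reagents that add atoms: triphenylphosphine, c1ccc(cc1)P(c1ccccc1)c1ccccc1
Why: SN2 quaternisation of the phosphine by the α-bromo imide, then deprotonation of the acidic acylmethylphosphonium salt by a mild amine, gives a carbonyl-stabilised, storable ylide.

Step 3
Reactants: 6 4-benzyl-3-[2-(triphenylphosphoranylidene)acetyl]oxazolidin-2-one; 7 syringaldehyde
Product: 8 4-benzyl-3-[(E)-3-(4-hydroxy-3,5-dimethoxyphenyl)prop-2-enoyl]oxazolidin-2-one
Conditions: toluene, 90 °C
Reagents that add atoms: none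
Why: Wittig olefination with a stabilised ylide is E-selective and runs under neutral conditions, so the free phenol of 7 needs no protection and the imide is not exposed to base.

Step 4
Reactants: 8 4-benzyl-3-[(E)-3-(4-hydroxy-3,5-dimethoxyphenyl)prop-2-enoyl]oxazolidin-2-one (the enantiomer that delivers the (2R,3R) ring); 9 vanillin
Product: 11 4-benzyl-3-[(2R,3R)-5-formyl-2-(4-hydroxy-3,5-dimethoxyphenyl)-7-methoxy-2,3-dihydrobenzofuran-3-carbonyl]oxazolidin-2-one, via quinone methide 10 (not isolated)
Conditions: Ag2O (3 equiv), 9 (5 equiv), 4 Å molecular sieves, CH2Cl2, rt, dark; 8 added over 8 h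
Reagents that add atoms: none
Why: Proposed new method: Ag2O takes one electron and one proton from each phenol, giving a sinapoyl radical with spin at C8 (both ring positions ortho to oxygen are methoxylated) and a vanillin radical with spin at C5 and O4. Radical–radical coupling of C8 with C5 and enolisation of the vanillin-derived dienone give the phenol–quinone methide 10, which closes ring B by 5-exo-trig conjugate addition of the ring C phenol to the quinone methide carbon (O1–C2) and so rearomatises ring A. The closest known reaction type is the Ag2O dehydrodimerisation of hydroxycinnamoyl esters and N-acyloxazolidinones to 8–5 phenylcoumarans, in which the C5 partner is a second cinnamoyl phenol; a para-formyl phenol without a conjugated side chain as C5 partner is the untested part. C3 is set in the C–C coupling, where the benzyl group of the auxiliary differentiates the two faces of the planar C8 radical. C2 is set in the ring closure, where the aryl group takes the face opposite the C3 acyl group and gives the more stable trans ring. The step needs cross-coupling over homo-coupling, which is served by the excess of cheap vanillin, by slow addition of 8 so that the persistent sinapoyl radical stays dilute, and by the fact that neither partner alone can form a phenylcoumaran. It needs C5 over O4 attack on vanillin, which is expected from the silver-bound phenoxide oxygen and the steric demand of the imide-bearing C8, as in the homodimerisations. It needs one C8 face, where only a moderate bias is expected; this is acceptable because the two trans products are diastereomers and 11 is isolated by chromatography or crystallisation.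

Step 5
Reactants: 11 4-benzyl-3-[(2R,3R)-5-formyl-2-(4-hydroxy-3,5-dimethoxyphenyl)-7-methoxy-2,3-dihydrobenzofuran-3-carbonyl]oxazolidin-2-one
Product: 12 4-benzyl-3-[(2R,3R)-5-(1,3-dioxolan-2-yl)-2-(4-hydroxy-3,5-dimethoxyphenyl)-7-methoxy-2,3-dihydrobenzofuran-3-carbonyl]oxazolidin-2-one
Conditions: HOCH2CH2OH, HC(OEt)3, p-TsOH·H2O (cat.), CH2Cl2, rt; Et3N quench
Reagents that add atoms: ethylene glycol, OCCO
Why: Acid-catalysed acetalisation driven by the orthoformate as water scavenger at room temperature; the mask keeps the ring C aldehyde from acting as aldol acceptor in step 8 and from being reduced in step 10, and it makes the ring C oxygen a poorer leaving group for base-induced opening of ring B in step 6.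

Step 6
Reactants: 12 4-benzyl-3-[(2R,3R)-5-(1,3-dioxolan-2-yl)-2-(4-hydroxy-3,5-dimethoxyphenyl)-7-methoxy-2,3-dihydrobenzofuran-3-carbonyl]oxazolidin-2-one; 4a (S)-4-benzyl-3-(2-bromoacetyl)oxazolidin-2-one
Product: 13 4-benzyl-3-[(2R,3R)-2-(4-{2-[(S)-4-benzyl-2-oxooxazolidin-3-yl]-2-oxoethoxy}-3,5-dimethoxyphenyl)-5-(1,3-dioxolan-2-yl)-7-methoxy-2,3-dihydrobenzofuran-3-carbonyl]oxazolidin-2-one
Conditions: K2CO3, acetone, rt
Reagents that add atoms: none
Why: Williamson etherification; SN2 at an unbranched α-halo carbonyl carbon is fast even for a 2,6-dimethoxyphenoxide, and the carbonate is too weak to enolise the α-branched C3 imide.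

Step 7
Reactants: 9 vanillin
Product: 14 3-methoxy-4-(triisopropylsilyloxy)benzaldehyde
Conditions: TIPSCl, imidazole, DMF, rt
Reagents that add atoms: chlorotriisopropylsilane, CC(C)[Si](Cl)(C(C)C)C(C)C
Why: Standard silylation of a phenol; the bulky aryl silyl ether survives boron enolates, Mitsunobu conditions, LiBH4 and dilute acid and is cleaved by fluoride.

Step 8
Reactants: 13 4-benzyl-3-[(2R,3R)-2-(4-{2-[(S)-4-benzyl-2-oxooxazolidin-3-yl]-2-oxoethoxy}-3,5-dimethoxyphenyl)-5-(1,3-dioxolan-2-yl)-7-methoxy-2,3-dihydrobenzofuran-3-carbonyl]oxazolidin-2-one; 14 3-methoxy-4-(triisopropylsilyloxy)benzaldehyde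
Product: 16 syn-aldol adduct of 13 and 14 with a (2S,3R)-2-aryloxy-3-hydroxy-3-[3-methoxy-4-(triisopropylsilyloxy)phenyl]propanoyl chain on the second oxazolidinone, via boron enolate 15 (not isolated)
Conditions: Bu2BOTf, iPr2NEt, CH2Cl2, −78 to 0 °C; 14, −78 to 0 °C; pH 7 buffer, MeOH, H2O2, 0 °C
Reagents that add atoms: dibutylboron triflate, CCCCB(CCCC)OS(=O)(=O)C(F)(F)F (boron and butyl groups are held only in intermediate 15)
Why: Evans syn-aldol reaction: the (Z)-boron enolate reacts through a Zimmerman–Traxler chair in which the (S)-auxiliary fixes the enolate face, so Cβ and Cα are set together as the syn pair independently of C2 and C3. Soft enolisation touches only the unbranched aryloxyacetyl imide, because the α-branched C3 imide is protected from deprotonation by allylic strain, and the dioxolane is expected to survive at low temperature with amine in excess.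

Step 9
Reactants: 16 syn-aldol adduct with the (2S,3R)-2-aryloxy-3-hydroxypropanoyl chain
Product: 17 4-nitrobenzoate of the Cα-inverted alcohol with a (2S,3S)-2-aryloxy-3-(4-nitrobenzoyloxy)propanoyl chain
Conditions: 4-O2NC6H4CO2H, PPh3, DIAD, toluene, −20 °C to rt
Reagents that add atoms: 4-nitrobenzoic acid, O=C(O)c1ccc(cc1)[N+](=O)[O-]
Why: Mitsunobu esterification of the only free hydroxyl proceeds by SN2 displacement of the oxyphosphonium group and inverts Cα, converting the threo (syn) into the erythro (anti) arrangement; the acidic nucleophile and the non-polar solvent disfavour ionisation of the benzylic centre.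

Step 10
Reactants: 17 4-nitrobenzoate with the (2S,3S)-2-aryloxy-3-(4-nitrobenzoyloxy)propanoyl chain
Product: 19 (2R,3S)-2-[4-({(1S,2R)-1,3-dihydroxy-1-[3-methoxy-4-(triisopropylsilyloxy)phenyl]propan-2-yl}oxy)-3,5-dimethoxyphenyl]-3-(hydroxymethyl)-7-methoxy-2,3-dihydrobenzofuran-5-carbaldehyde, via dioxolane triol 18 (not isolated)
Conditions: LiBH4, MeOH, THF, 0 °C to rt; then 1 M HCl to pH 2, THF–H2O, 0 °C to rt
Reagents that add atoms: water, O
Why: Reductive cleavage of N-acyloxazolidinones by LiBH4 turns both imides into primary alcohols and releases both auxiliaries, and the activated nitrobenzoate is reduced off Cα in the same operation. The acidic quench destroys the hydride before it hydrolyses the electron-rich aryl dioxolane. The ring D silyl ether stays on, so no phenoxide can expel the Cα ester as a quinone methide.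

Step 11
Reactants: 19 (2R,3S)-2-[4-({(1S,2R)-1,3-dihydroxy-1-[3-methoxy-4-(triisopropylsilyloxy)phenyl]propan-2-yl}oxy)-3,5-dimethoxyphenyl]-3-(hydroxymethyl)-7-methoxy-2,3-dihydrobenzofuran-5-carbaldehyde
Product: 20 (2R,3S)-2-(4-{[(1S,2R)-1,3-dihydroxy-1-(4-hydroxy-3-methoxyphenyl)propan-2-yl]oxy}-3,5-dimethoxyphenyl)-3-(hydroxymethyl)-7-methoxy-2,3-dihydrobenzofuran-5-carbaldehyde
Conditions: Bu4NF, AcOH, THF, 0 °C
Reagents that add atoms: none
Why: Fluoride cleaves the aryl silyl ether selectively; the acetic acid buffer keeps the freed para-hydroxybenzylic carbinol and the aldehyde away from basic conditions, and no stereocentre is touched.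

## Compound list

1 | 4-benzyloxazolidin-2-one (the auxiliary for step 4, as a single enantiomer; its stereocentre is left unspecified in the SMILES here and in the compounds that carry it) | O=C1OCC(Cc2ccccc2)N1 | starting material
2 | bromoacetyl bromide | BrCC(=O)Br | starting material
3 | lithium salt of 4-benzyloxazolidin-2-one | [Li]N1C(Cc2ccccc2)COC1=O | intermediate
4 | 4-benzyl-3-(2-bromoacetyl)oxazolidin-2-one | O=C(CBr)N1C(Cc2ccccc2)COC1=O | intermediate
4a | (S)-4-benzyl-3-(2-bromoacetyl)oxazolidin-2-one (for step 6; made from 4-benzyloxazolidin-2-one of this configuration by the method of step 1) | O=C(CBr)N1[C@@H](Cc2ccccc2)COC1=O | intermediate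
5 | [2-(4-benzyl-2-oxooxazolidin-3-yl)-2-oxoethyl]triphenylphosphonium bromide | [Br-].O=C(C[P+](c1ccccc1)(c1ccccc1)c1ccccc1)N1C(Cc2ccccc2)COC1=O | intermediate
6 | 4-benzyl-3-[2-(triphenylphosphoranylidene)acetyl]oxazolidin-2-one | O=C(C=P(c1ccccc1)(c1ccccc1)c1ccccc1)N1C(Cc2ccccc2)COC1=O | intermediate
7 | syringaldehyde (4-hydroxy-3,5-dimethoxybenzaldehyde) | COc1cc(C=O)cc(OC)c1O | starting material
8 | 4-benzyl-3-[(E)-3-(4-hydroxy-3,5-dimethoxyphenyl)prop-2-enoyl]oxazolidin-2-one | COc1cc(/C=C/C(=O)N2C(Cc3ccccc3)COC2=O)cc(OC)c1O | intermediate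
9 | vanillin | COc1cc(C=O)ccc1O | starting material
10 | 4-benzyl-3-[(2S)-3-(3,5-dimethoxy-4-oxocyclohexa-2,5-dien-1-ylidene)-2-(5-formyl-2-hydroxy-3-methoxyphenyl)propanoyl]oxazolidin-2-one (quinone methide) | COC1=CC(=C[C@H](C(=O)N2C(Cc3ccccc3)COC2=O)c2cc(C=O)cc(OC)c2O)C=C(OC)C1=O | intermediate
11 | 4-benzyl-3-[(2R,3R)-5-formyl-2-(4-hydroxy-3,5-dimethoxyphenyl)-7-methoxy-2,3-dihydrobenzofuran-3-carbonyl]oxazolidin-2-one | COc1cc([C@@H]2Oc3c(OC)cc(C=O)cc3[C@H]2C(=O)N2C(Cc3ccccc3)COC2=O)cc(OC)c1O | intermediate
12 | 4-benzyl-3-[(2R,3R)-5-(1,3-dioxolan-2-yl)-2-(4-hydroxy-3,5-dimethoxyphenyl)-7-methoxy-2,3-dihydrobenzofuran-3-carbonyl]oxazolidin-2-one | COc1cc([C@@H]2Oc3c(OC)cc(C4OCCO4)cc3[C@H]2C(=O)N2C(Cc3ccccc3)COC2=O)cc(OC)c1O | intermediate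
13 | 4-benzyl-3-[(2R,3R)-2-(4-{2-[(S)-4-benzyl-2-oxooxazolidin-3-yl]-2-oxoethoxy}-3,5-dimethoxyphenyl)-5-(1,3-dioxolan-2-yl)-7-methoxy-2,3-dihydrobenzofuran-3-carbonyl]oxazolidin-2-one | COc1cc([C@@H]2Oc3c(OC)cc(C4OCCO4)cc3[C@H]2C(=O)N2C(Cc3ccccc3)COC2=O)cc(OC)c1OCC(=O)N1[C@@H](Cc2ccccc2)COC1=O | intermediate
14 | 3-methoxy-4-(triisopropylsilyloxy)benzaldehyde | COc1cc(C=O)ccc1O[Si](C(C)C)(C(C)C)C(C)C | intermediate
15 | (Z)-dibutylboron enolate of the aryloxyacetyl imide of 13 | COc1cc([C@@H]2Oc3c(OC)cc(C4OCCO4)cc3[C@H]2C(=O)N2C(Cc3ccccc3)COC2=O)cc(OC)c1O/C=C(\OB(CCCC)CCCC)N1[C@@H](Cc2ccccc2)COC1=O | intermediate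
16 | syn-aldol adduct: 13 in which the aryloxyacetyl group has become (2S,3R)-2-aryloxy-3-hydroxy-3-[3-methoxy-4-(triisopropylsilyloxy)phenyl]propanoyl | COc1cc([C@@H]2Oc3c(OC)cc(C4OCCO4)cc3[C@H]2C(=O)N2C(Cc3ccccc3)COC2=O)cc(OC)c1O[C@@H]([C@H](O)c1ccc(O[Si](C(C)C)(C(C)C)C(C)C)c(OC)c1)C(=O)N1[C@@H](Cc2ccccc2)COC1=O | intermediate
17 | Cα-inverted 4-nitrobenzoate: (2S,3S)-2-aryloxy-3-(4-nitrobenzoyloxy)-3-[3-methoxy-4-(triisopropylsilyloxy)phenyl]propanoyl imide | COc1cc([C@@H]2Oc3c(OC)cc(C4OCCO4)cc3[C@H]2C(=O)N2C(Cc3ccccc3)COC2=O)cc(OC)c1O[C@@H]([C@@H](OC(=O)c1ccc(cc1)[N+](=O)[O-])c1ccc(O[Si](C(C)C)(C(C)C)C(C)C)c(OC)c1)C(=O)N1[C@@H](Cc2ccccc2)COC1=O | intermediate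
18 | (1S,2R)-2-{4-[(2R,3S)-5-(1,3-dioxolan-2-yl)-3-(hydroxymethyl)-7-methoxy-2,3-dihydrobenzofuran-2-yl]-2,6-dimethoxyphenoxy}-1-[3-methoxy-4-(triisopropylsilyloxy)phenyl]propane-1,3-diol | COc1cc([C@@H]2Oc3c(OC)cc(C4OCCO4)cc3[C@H]2CO)cc(OC)c1O[C@@H]([C@@H](O)c1ccc(O[Si](C(C)C)(C(C)C)C(C)C)c(OC)c1)CO | intermediate
19 | (2R,3S)-2-[4-({(1S,2R)-1,3-dihydroxy-1-[3-methoxy-4-(triisopropylsilyloxy)phenyl]propan-2-yl}oxy)-3,5-dimethoxyphenyl]-3-(hydroxymethyl)-7-methoxy-2,3-dihydrobenzofuran-5-carbaldehyde | COc1cc([C@@H]2Oc3c(OC)cc(C=O)cc3[C@H]2CO)cc(OC)c1O[C@@H]([C@@H](O)c1ccc(O[Si](C(C)C)(C(C)C)C(C)C)c(OC)c1)CO | intermediate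
20 | (2R,3S)-2-(4-{[(1S,2R)-1,3-dihydroxy-1-(4-hydroxy-3-methoxyphenyl)propan-2-yl]oxy}-3,5-dimethoxyphenyl)-3-(hydroxymethyl)-7-methoxy-2,3-dihydrobenzofuran-5-carbaldehyde | COc1cc([C@H](O)[C@@H](CO)Oc2c(OC)cc([C@@H]3Oc4c(OC)cc(C=O)cc4[C@H]3CO)cc2OC)ccc1O | target

## Step count and least certain steps

Total step count: 11. Longest linear sequence: 10 steps (steps 1 to 6 and 8 to 11); step 7 is a one-step side branch. Step 1 is counted once; it also supplies 4a, in the same run if 4 and 4a share a configuration and as a second one-step side branch if they differ.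

**Step 4 (carries the label "Proposed new method:").** The most likely failure is that each partner couples with itself, giving 8–8 dimers of 8 and 5–5 dimers of vanillin, because the two phenols differ in oxidation potential. Attack at O4 of vanillin instead of C5 and weak facial selectivity at C8 are further risks. The fallback uses the known partner class. It sets out from 8 and couples it under the same Ag2O conditions with commercial ethyl ferulate, a cinnamoyl phenol of comparable oxidation potential. The product is 4-benzyl-3-[(2R,3R)-5-[(E)-3-ethoxy-3-oxoprop-1-enyl]-2-(4-hydroxy-3,5-dimethoxyphenyl)-7-methoxy-2,3-dihydrobenzofuran-3-carbonyl]oxazolidin-2-one F1, separated from ferulate homodimers and from its diastereomer. The only remaining alkene is dihydroxylated (K2OsO2(OH)4 cat., N-methylmorpholine N-oxide, acetone–water) to the ethyl 2,3-dihydroxypropanoate F2. Brief NaIO4 cleavage at 0 °C then gives the ring C aldehyde, and the route is rejoined at 11.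

**Step 9.** Dehydration of the β-hydroxy imide to the α-aryloxycinnamoyl imide may compete with substitution, since the Cβ hydrogen is acidic. Partial ionisation at the electron-rich benzylic Cα would erode the inversion. The fallback sets out from 16 and moves the inversion behind the reduction:

- LiBH4 with neutral work-up gives the threo triol with intact dioxolane, F3.
- TBSCl (2 equiv) and imidazole silylate the two primary hydroxyls to give the bis(tert-butyldimethylsilyl) ether F4, which has no acidic Cβ hydrogen next to a carbonyl.
- The same Mitsunobu esterification gives the inverted 4-nitrobenzoate F5.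
- LiBH4 removes the ester to give the erythro alcohol F6.
- 1 M HCl in THF–H2O removes the two alkyl silyl ethers and the dioxolane, and the route is rejoined at 19.

**Step 3.** The olefination may stall, because the acidic phenol of 7 can protonate ylide 6 and the aldehyde is electron-rich. The fallback forms the imide C–N bond instead of the alkene. It sets out from 1 through its lithium salt 3. Commercial sinapic acid is acetylated (Ac2O, pyridine) to 4-acetoxy-3,5-dimethoxycinnamic acid F7 and converted with (COCl)2 and catalytic DMF into the acid chloride F8. Acylation of 3 gives the O-acetyl sinapoyl imide F9. The aryl acetate is removed with pyrrolidine in CH2Cl2 at 0 °C, and the route is rejoined at 8.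

**Step 5.** Acid may ionise the C2–O1 bond, which is para to the free ring A phenol, so that ring B opens and the cation is captured by the diol. The fallback inverts the order so that the phenol is alkylated before any acid is used. It sets out from 11, which is alkylated with 4a (K2CO3, acetone, rt) to the aldehyde bis-imide F10. Acetalisation under the conditions of step 5 then rejoins the route at 13.

## Further compounds

F1 | step 4 | 4-benzyl-3-[(2R,3R)-5-[(E)-3-ethoxy-3-oxoprop-1-enyl]-2-(4-hydroxy-3,5-dimethoxyphenyl)-7-methoxy-2,3-dihydrobenzofuran-3-carbonyl]oxazolidin-2-one | COc1cc([C@@H]2Oc3c(OC)cc(/C=C/C(=O)OCC)cc3[C@H]2C(=O)N2C(Cc3ccccc3)COC2=O)cc(OC)c1O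
F2 | step 4 | ethyl 2,3-dihydroxy-3-[(2R,3R)-3-(4-benzyl-2-oxooxazolidine-3-carbonyl)-2-(4-hydroxy-3,5-dimethoxyphenyl)-7-methoxy-2,3-dihydrobenzofuran-5-yl]propanoate (syn diol, both diastereomers; the two new carbinol centres are left undefined because the cleavage destroys them) | COc1cc([C@@H]2Oc3c(OC)cc(C(O)C(O)C(=O)OCC)cc3[C@H]2C(=O)N2C(Cc3ccccc3)COC2=O)cc(OC)c1O
F3 | step 9 | (1R,2R)-2-{4-[(2R,3S)-5-(1,3-dioxolan-2-yl)-3-(hydroxymethyl)-7-methoxy-2,3-dihydrobenzofuran-2-yl]-2,6-dimethoxyphenoxy}-1-[3-methoxy-4-(triisopropylsilyloxy)phenyl]propane-1,3-diol | COc1cc([C@@H]2Oc3c(OC)cc(C4OCCO4)cc3[C@H]2CO)cc(OC)c1O[C@@H]([C@H](O)c1ccc(O[Si](C(C)C)(C(C)C)C(C)C)c(OC)c1)CO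
F4 | step 9 | (1R,2R)-3-(tert-butyldimethylsilyloxy)-2-{4-[(2R,3S)-3-(tert-butyldimethylsilyloxymethyl)-5-(1,3-dioxolan-2-yl)-7-methoxy-2,3-dihydrobenzofuran-2-yl]-2,6-dimethoxyphenoxy}-1-[3-methoxy-4-(triisopropylsilyloxy)phenyl]propan-1-ol | COc1cc([C@@H]2Oc3c(OC)cc(C4OCCO4)cc3[C@H]2CO[Si](C)(C)C(C)(C)C)cc(OC)c1O[C@@H]([C@H](O)c1ccc(O[Si](C(C)C)(C(C)C)C(C)C)c(OC)c1)CO[Si](C)(C)C(C)(C)C
F5 | step 9 | (1S,2R)-3-(tert-butyldimethylsilyloxy)-2-{4-[(2R,3S)-3-(tert-butyldimethylsilyloxymethyl)-5-(1,3-dioxolan-2-yl)-7-methoxy-2,3-dihydrobenzofuran-2-yl]-2,6-dimethoxyphenoxy}-1-[3-methoxy-4-(triisopropylsilyloxy)phenyl]propyl 4-nitrobenzoate | COc1cc([C@@H]2Oc3c(OC)cc(C4OCCO4)cc3[C@H]2CO[Si](C)(C)C(C)(C)C)cc(OC)c1O[C@@H]([C@@H](OC(=O)c1ccc(cc1)[N+](=O)[O-])c1ccc(O[Si](C(C)C)(C(C)C)C(C)C)c(OC)c1)CO[Si](C)(C)C(C)(C)C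
F6 | step 9 | (1S,2R)-3-(tert-butyldimethylsilyloxy)-2-{4-[(2R,3S)-3-(tert-butyldimethylsilyloxymethyl)-5-(1,3-dioxolan-2-yl)-7-methoxy-2,3-dihydrobenzofuran-2-yl]-2,6-dimethoxyphenoxy}-1-[3-methoxy-4-(triisopropylsilyloxy)phenyl]propan-1-ol | COc1cc([C@@H]2Oc3c(OC)cc(C4OCCO4)cc3[C@H]2CO[Si](C)(C)C(C)(C)C)cc(OC)c1O[C@@H]([C@@H](O)c1ccc(O[Si](C(C)C)(C(C)C)C(C)C)c(OC)c1)CO[Si](C)(C)C(C)(C)C
F7 | step 3 | (E)-3-(4-acetoxy-3,5-dimethoxyphenyl)prop-2-enoic acid | COc1cc(/C=C/C(=O)O)cc(OC)c1OC(C)=O
F8 | step 3 | (E)-3-(4-acetoxy-3,5-dimethoxyphenyl)prop-2-enoyl chloride | COc1cc(/C=C/C(=O)Cl)cc(OC)c1OC(C)=O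
F9 | step 3 | 3-[(E)-3-(4-acetoxy-3,5-dimethoxyphenyl)prop-2-enoyl]-4-benzyloxazolidin-2-one | COc1cc(/C=C/C(=O)N2C(Cc3ccccc3)COC2=O)cc(OC)c1OC(C)=O
F10 | step 5 | 4-benzyl-3-[(2R,3R)-2-(4-{2-[(S)-4-benzyl-2-oxooxazolidin-3-yl]-2-oxoethoxy}-3,5-dimethoxyphenyl)-5-formyl-7-methoxy-2,3-dihydrobenzofuran-3-carbonyl]oxazolidin-2-one | COc1cc([C@@H]2Oc3c(OC)cc(C=O)cc3[C@H]2C(=O)N2C(Cc3ccccc3)COC2=O)cc(OC)c1OCC(=O)N1[C@@H](Cc2ccccc2)COC1=O
A1 | alternative 1 | ethyl (2S,3S)-3-[4-(benzyloxy)-3-methoxyphenyl]-2-{4-[(2R,3S)-3-(tert-butyldimethylsilyloxymethyl)-5-(1,3-dioxolan-2-yl)-7-methoxy-2,3-dihydrobenzofuran-2-yl]-2,6-dimethoxyphenoxy}-3-hydroxypropanoate (erythro) | COc1cc([C@H](O)[C@@H](C(=O)OCC)Oc2c(OC)cc([C@@H]3Oc4c(OC)cc(C5OCCO5)cc4[C@H]3CO[Si](C)(C)C(C)(C)C)cc2OC)ccc1OCc1ccccc1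
A2 | alternative 1 | 4-[(2R,3S)-3-(tert-butyldimethylsilyloxymethyl)-5-(1,3-dioxolan-2-yl)-7-methoxy-2,3-dihydrobenzofuran-2-yl]-2,6-dimethoxyphenol | COc1cc([C@@H]2Oc3c(OC)cc(C4OCCO4)cc3[C@H]2CO[Si](C)(C)C(C)(C)C)cc(OC)c1O
A3 | alternative 1 | ethyl diazoacetate | CCOC(=O)C=[N+]=[N-]
A4 | alternative 1 | 4-(benzyloxy)-3-methoxybenzaldehyde | COc1cc(C=O)ccc1OCc1ccccc1
A5 | alternative 2 | methyl (2R,3R)-5-bromo-2-[3,5-dimethoxy-4-(methylsulfonyloxy)phenyl]-7-methoxy-2,3-dihydrobenzofuran-3-carboxylate (trans) | COc1cc([C@@H]2Oc3c(OC)cc(Br)cc3[C@H]2C(=O)OC)cc(OC)c1OS(C)(=O)=O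
A6 | alternative 2 | (2R)-6-bromo-2-[3,5-dimethoxy-4-(methylsulfonyloxy)phenyl]-8-methoxychroman-4-one | COc1cc([C@H]2CC(=O)c3cc(Br)cc(OC)c3O2)cc(OC)c1OS(C)(=O)=O
A7 | alternative 3 | methyl 2-[4-(benzyloxy)-3,5-dimethoxyphenyl]-5-formyl-7-methoxybenzofuran-3-carboxylate | COC(=O)c1c(-c2cc(OC)c(OCc3ccccc3)c(OC)c2)oc2c(OC)cc(C=O)cc12
A8 | alternative 3 | 3-{[4-(benzyloxy)-3,5-dimethoxyphenyl]ethynyl}-4-hydroxy-5-methoxybenzaldehyde | COc1cc(C=O)cc(C#Cc2cc(OC)c(OCc3ccccc3)c(OC)c2)c1O
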